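The runs are simulated from invented constants; the scatter is artificial.

4 questions stand on this flask; the two orders I take from ratios of starting rates, and the other two answers I reach through one number: the share of the target present that disappears each minute.

| flask | starting material | catalyst | time |
|---|---|---|---|
| Wednesday's | 0.800 M | 0.00160 M |  |
| Saturday's | 0.400 M | 0.00160 M |  |
| Thursday's | 0.800 M | 0.00240 M |  |
| Monday's | 2.40 M | 0.00320 M | 7.7 min |

| Wednesday's run: time / min | Wednesday's run: [target] / M | Saturday's run: time / min | Saturday's run: [target] / M | Thursday's run: time / min | Thursday's run: [target] / M |
|---|---|---|---|---|---|
| 0.44 | 0.0488 | 0.44 | 0.0310 | 0.44 | 0.0709 |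
| 1.3 | 0.1330 | 1.3 | 0.0737 | 1.3 | 0.1930 |
| 2.5 | 0.2284 | 2.5 | 0.1250 | 2.5 | 0.3143 |
| 4.0 | 0.3124 | 4.0 | 0.1640 | 4.0 | 0.4125 |
| 5.8 | 0.3737 | 5.8 | 0.1965 | 5.8 | 0.4648 |
| 7.7 | 0.4092 | 7.7 | 0.2061 | 7.7 | 0.4729 |

(readings scatter by 0.002 M)

- the exponent of [catalyst] in the starting rate at the charge of the Wednesday's run (at the point where two percent of the starting material have become target)
- the exponent of [starting material] in the starting rate at the charge of the Wednesday's run (at the point where two percent of the starting material have become target) (one fixed amount of target, the same in the runs compared)
- target in the Monday's run at 7.7 min, as a share of the starting material charged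
- which of these the readings show (the product binds the substrate / the product ties up the catalyst / two substrates go astray together / the product decays / nothing beyond the main steps)

- Overall: starting material -> target, with catalyst as catalyst.
- Constant volume, constant temperature.
- Bound and free are read together.
- An order is taken over about fifteen percent of the charge, up and down.

Taking the average rates up to the second and third readings and running them back to zero time, I read starting rates of 0.114 M min⁻¹ in Wednesday's flask, 0.173 M min⁻¹ in Thursday's and 0.0639 M min⁻¹ in Saturday's. Thursday's flask against Wednesday's gives me a catalyst order of 1.03, and Saturday's smaller charge gives a starting-material order of 0.836.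

With a catalyst order near one, I expect Wednesday's flask at 5.8 min and Thursday's at 3.87 min to have turned equal shares of their charge, since both have had equal catalyst-time. Yet target stands at 46.7% of the charge in Wednesday's flask and at 50.5% in Thursday's, higher after the shorter clock time. I read that gap as target lost, and I divide it by the difference between the areas under the two share-against-time curves, 1.66 min against 1.16 min. This gives the leak, the share of the target present that disappears per minute, of 0.0743 min⁻¹.

The second way uses Saturday's flask alone. I treat its formation as pseudo-first-order, with 0.160 min⁻¹ of the remaining starting material turning per minute. Midway through its last interval, target stands at 50.3% of the charge and the area is 2.25 min. Balancing formation against leak and the observed rise gives 0.0773 min⁻¹, which is 1.04 times the leak of the first way, with Saturday's flask holding half the starting material of Wednesday's, so I answer that the product decays.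

For Monday's flask I scale the formation constant to 0.238 min⁻¹. Target in that flask then crosses from gaining to losing at 7.10 min, earlier than the time asked, and my share at 7.7 min is 58.8%.

The forecast differs from mine, with orders 1 and 0.68, 46% and the choice the product ties up the catalyst, on the words: “Product tying up catalyst fits, with substrate partly protecting it.”

Monday's flask gives 62.0% of its charge at 7.7 min, the orders at Wednesday's charge come out at 1.0 in catalyst and 0.82 in starting material, and the readings show the product decays.

    catalyst + starting material ⇌ catalyst-substrate complex, settled at all times (0.3220 L mol⁻¹)
    catalyst-substrate complex → target + catalyst (351.6 min⁻¹)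
    target → decomposed product (0.07500 min⁻¹)

Applied to that share, the leak I read from the runs, 0.0743 min⁻¹, gives my own estimate of the loss of target from Monday's flask at 7.7 min: about 0.111 M min⁻¹.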